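**Plan**

- Retrosynthetic cuts (prostanoid numbering): O12–Si; C6–C7 (to a Z enol triflate at C7 and an E alkenylboronate); C7–C8 (a formyl carbon); the C10=C11 bromo-enone back to a saturated C9 ketone with OH on C10; then C9–C10; finally C12–C8 and C12–C11 (two allyl groups on an ester carbon) and C13–C14 (alkyne C–H functionalisation).
- Enabling feature: in the five-membered ring C8–C12, C9 (ketone) and C10 (C–Br) are neighbours that can both begin as formyl carbons. Breaking C9–C10 therefore leaves an achiral 3,3-disubstituted glutaraldehyde whose two CH2CHO arms are enantiotopic about the carbinol carbon C12.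
- Forward order: the open-chain dialdehyde is built in four steps, the only ring closes in step 5, C10 goes OH → Br → bromo-enone, and the C1–C6 chain is joined last at C6–C7.
- Stereochemistry: C12 (R) from the chiral carbene deciding which arm becomes the ketone; 14Z from syn semihydrogenation; 7Z from a chelation-controlled enol triflate coupled with retention; 5E from syn hydroboration.

Key step: step 5

Assumption: the sense of induction of the triazolylidene on this new substrate class cannot be predicted with certainty; the (5aR,10bS) salt is written, and its mirror image would be used if the ring closed into the (2S,4S) series.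

**Route**

Step 1
Reactants: 1 hept-1-yne; 2 ethyl diazoacetate
Product: 3 ethyl non-3-ynoate
Conditions: CuI (5 mol%), MeCN, rt
Reagents that add atoms: none
Why: Copper-catalysed coupling of a terminal alkyne with a diazo ester (formal insertion of the carbene carbon into the alkynyl C–H bond, with loss of N2) gives the β,γ-alkynoate, and the base-free conditions keep it from isomerising to the allenoate.

Step 2
Reactants: 3 ethyl non-3-ynoate; 4 allylmagnesium bromide
Product: 6 4-(oct-2-yn-1-yl)hepta-1,6-dien-4-ol, via ketone 5 (not isolated)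
Conditions: 4 (2.6 equiv), anhydrous CeCl3 (2.6 equiv), THF, −78 → 0 °C; aq. NH4Cl
Reagents that add atoms: none
Why: Double Grignard addition to an ester (the intermediate ketone is more electrophilic than the ester and takes the second allyl group), in the organocerium variant that suppresses deprotonation of the doubly activated propargylic CH2.

Step 3
Reactants: 6 4-(oct-2-yn-1-yl)hepta-1,6-dien-4-ol
Product: 7 triethyl{[4-(oct-2-yn-1-yl)hepta-1,6-dien-4-yl]oxy}silane
Conditions: Et3SiOTf (1.3 equiv), 2,6-lutidine (2 equiv), CH2Cl2, −78 → 0 °C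
Reagents that add atoms: triethylsilyl trifluoromethanesulfonate, CC[Si](CC)(CC)OS(=O)(=O)C(F)(F)F
Why: Silylation of a hindered tertiary alcohol with a silyl triflate and a non-nucleophilic base is standard, and the Et3Si ether is stable to the later steps yet removable with fluoride at the end.

Step 4
Reactants: 7 triethyl{[4-(oct-2-yn-1-yl)hepta-1,6-dien-4-yl]oxy}silane
Product: 9 3-(oct-2-yn-1-yl)-3-[(triethylsilyl)oxy]pentanedial, via tetrol 8 (not isolated)
Conditions: OsO4 (2 mol%), N-methylmorpholine N-oxide (2.4 equiv), acetone/H2O, rt; then NaIO4 (2.5 equiv), pH 7 buffer, 0 °C → rt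
Reagents that add atoms: N-methylmorpholine N-oxide, C[N+]1([O-])CCOCC1; water, O
Why: Catalytic syn-dihydroxylation of the two terminal alkenes followed by periodate glycol cleavage (two-stage Lemieux–Johnson degradation) removes one carbon from each allyl arm; OsO4 reacts far faster with monosubstituted alkenes than with the internal alkyne, which is why C14–C15 is carried as an alkyne here.

Step 5
Reactants: 9 3-(oct-2-yn-1-yl)-3-[(triethylsilyl)oxy]pentanedial
Product: 10 (2R,4R)-2-hydroxy-4-(oct-2-yn-1-yl)-4-[(triethylsilyl)oxy]cyclopentan-1-one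
Conditions: (5aR,10bS)-2-(pentafluorophenyl)-5a,10b-dihydro-4H,6H-indeno[2,1-b][1,2,4]triazolo[4,3-d][1,4]oxazin-2-ium tetrafluoroborate (10 mol%), i-Pr2NEt (10 mol%), toluene (0.02 M), 0 °C → rt; AcOH quench at full conversion; chromatography
Reagents that add atoms: none
Why: Proposed new method: the triazolylidene released by the amine adds reversibly to either formyl group of 9 and, after proton transfer, the resulting enaminol makes that carbon (C9) an acyl-anion equivalent that attacks the other formyl carbon (C10), the adduct then expelling the carbene to leave the C9 ketone beside the C10 carbinol. The closest known reactions are the azolium-catalysed cyclisation of 1,5-dialdehydes to 2-hydroxycyclopentanones and the enantioselective intramolecular aldehyde–ketone benzoin reaction; new here is the use of this closure to tell apart the two enantiotopic arms of a 3,3-disubstituted glutaraldehyde. The five-membered ring closes in a 5-exo-trig mode, favoured over oligomerisation by the gem-disubstitution at C12 and by high dilution. C10 is set by the catalyst, whose indane wall leaves one face of the hydrogen-bonded acceptor aldehyde open, and C12 follows from it because the substrate should close through the envelope in which the acceptor C=O points away from the bulky Et3SiO group (OH trans to OSiEt3), so that the two preferences together decide which arm becomes the ketone. The step needs kinetic control, since ring reopening or enediol tautomerism would exchange C9 and C10 and so erase C12, and silanol must not be eliminated from the β-silyloxy aldehyde; the weak amine base, the low temperature and the acidic quench are chosen for this. The cis isomer, which for the same C10 configuration carries the opposite C12, is removed by chromatography at this stage.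

Step 6
Reactants: 10 (2R,4R)-2-hydroxy-4-(oct-2-yn-1-yl)-4-[(triethylsilyl)oxy]cyclopentan-1-one
Product: 11 (2R,4R)-2-hydroxy-4-[(2Z)-oct-2-en-1-yl]-4-[(triethylsilyl)oxy]cyclopentan-1-one
Conditions: H2 (1 atm), Pd on CaCO3 poisoned with Pb(OAc)2, quinoline, EtOAc, rt
Reagents that add atoms: none
Why: Semihydrogenation on lead-poisoned palladium delivers both hydrogens to one face of the alkyne and stops at the Z alkene, while the ketol and the silyl ether are inert.

Step 7
Reactants: 11 (2R,4R)-2-hydroxy-4-[(2Z)-oct-2-en-1-yl]-4-[(triethylsilyl)oxy]cyclopentan-1-one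
Product: 12 (2S,4S)-2-bromo-4-[(2Z)-oct-2-en-1-yl]-4-[(triethylsilyl)oxy]cyclopentan-1-one
Conditions: CBr4 (1.3 equiv), PPh3 (1.3 equiv, added last in portions), CH2Cl2, 0 °C
Reagents that add atoms: carbon tetrabromide, BrC(Br)(Br)Br
Why: Appel reaction, in which bromide displaces the oxyphosphonium group at the carbonyl-activated C10 with inversion (the configuration there is of no consequence later), placing bromine on C10 without any electrophilic bromine that would attack the Z alkene.

Step 8
Reactants: 12 (2S,4S)-2-bromo-4-[(2Z)-oct-2-en-1-yl]-4-[(triethylsilyl)oxy]cyclopentan-1-one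
Product: 14 (4S)-2-bromo-4-[(2Z)-oct-2-en-1-yl]-2-(phenylselanyl)-4-[(triethylsilyl)oxy]cyclopentan-1-one (C2 epimers), via lithium bromo enolate 13 (not isolated)
Conditions: LiN(SiMe3)2 (1.05 equiv), THF, −78 °C; then PhSeBr (1.05 equiv), −78 °C; aq. NaHCO3
Reagents that add atoms: benzeneselenenyl bromide, Br[Se]c1ccccc1
Why: Enolate selenenylation: LiN(SiMe3)2 is known to deprotonate α-bromo ketones at the more acidic bromine-bearing carbon (here C10, also less hindered than C8 next to the quaternary C12), and the bromo enolate captures PhSeBr on carbon far faster than PhSeBr can add to the Z alkene.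

Step 9
Reactants: 14 (4S)-2-bromo-4-[(2Z)-oct-2-en-1-yl]-2-(phenylselanyl)-4-[(triethylsilyl)oxy]cyclopentan-1-one
Product: 16 (4S)-2-bromo-4-[(2Z)-oct-2-en-1-yl]-4-[(triethylsilyl)oxy]cyclopent-2-en-1-one, via selenoxide 15 (not isolated)
Conditions: NaIO4 (2 equiv), NaHCO3, THF/H2O, 0 °C → rt
Reagents that add atoms: none
Why: Selenoxide syn elimination, known for α-halo-α-seleno ketones: only C11 carries β-hydrogens, so the alkene can form only at C10=C11 with bromine kept on C10, and periodate leaves the Z alkene untouched.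

Step 10
Reactants: 16 (4S)-2-bromo-4-[(2Z)-oct-2-en-1-yl]-4-[(triethylsilyl)oxy]cyclopent-2-en-1-one
Product: 18 (4R,5Z)-2-bromo-5-(hydroxymethylidene)-4-[(2Z)-oct-2-en-1-yl]-4-[(triethylsilyl)oxy]cyclopent-2-en-1-one, via lithium dienolate 17 (not isolated)
Conditions: LiN(SiMe3)2 (1.1 equiv), THF, −78 °C; then CF3CH2OCHO (1.5 equiv), −78 → −40 °C; cold dilute aq. HCl to pH 3
Reagents that add atoms: 2,2,2-trifluoroethyl formate, O=COCC(F)(F)F
Why: Claisen-type C-formylation of the lithium dienolate, which can form only at C8 (C10 has no hydrogen) and cannot expel silanolate without creating a cyclopentadienone; trifluoroethyl formate formylates lithium enolates at −78 °C without free alkoxide, and the product rests as the hydrogen-bonded Z enol.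

Step 11
Reactants: 18 (4R,5Z)-2-bromo-5-(hydroxymethylidene)-4-[(2Z)-oct-2-en-1-yl]-4-[(triethylsilyl)oxy]cyclopent-2-en-1-one
Product: 20 (Z)-{(5R)-3-bromo-5-[(2Z)-oct-2-en-1-yl]-2-oxo-5-[(triethylsilyl)oxy]cyclopent-3-en-1-ylidene}methyl trifluoromethanesulfonate, via lithium chelate 19 (not isolated)
Conditions: LiOTf (1.5 equiv), i-Pr2NEt (1.3 equiv), CH2Cl2, −78 °C; then Tf2O (1.1 equiv), −78 °C
Reagents that add atoms: trifluoromethanesulfonic anhydride, O=S(=O)(OS(=O)(=O)C(F)(F)F)C(F)(F)F
Why: Chelation-controlled enol triflation, as used for Z enol triflates of β-keto esters: the lithium chelate holds the formyl-derived oxygen cis to the ring carbonyl and sulfonylation occurs on that less hindered oxygen, giving the Z triflate, which is also the less crowded isomer because the E position is flanked by the quaternary C12.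

Step 12
Reactants: 21 methyl hex-5-ynoate
Product: 22 methyl (5E)-6-(4,4,5,5-tetramethyl-1,3,2-dioxaborolan-2-yl)hex-5-enoate
Conditions: pinacolborane (1.1 equiv), Cp2Zr(H)Cl (5 mol%), Et3N (10 mol%), CH2Cl2, rt
Reagents that add atoms: pinacolborane, CC1(C)OBOC1(C)C
Why: Zirconium-catalysed hydroboration of a terminal alkyne is a syn, anti-Markovnikov addition that gives the E alkenylboronate and leaves the ester untouched.

Step 13
Reactants: 20 the Z enol triflate; 22 methyl (5E)-6-(4,4,5,5-tetramethyl-1,3,2-dioxaborolan-2-yl)hex-5-enoate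
Product: 23 methyl (5E,7Z,12R,14Z)-10-bromo-9-oxo-12-[(triethylsilyl)oxy]prosta-5,7,10,14-tetraen-1-oate
Conditions: 22 (1.1 equiv), Pd(PPh3)4 (5 mol%), K3PO4 (2 equiv), THF/H2O (10:1), rt, dark
Reagents that add atoms: none
Why: Suzuki–Miyaura coupling: zerovalent palladium should insert into the vinylogous acyl triflate at room temperature much faster than into the C10–Br bond of the α-bromo enone, and every elementary step retains alkene geometry, so the Z triflate and the E boronate give the 5E,7Z diene.

Step 14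
Reactants: 23 methyl (5E,7Z,12R,14Z)-10-bromo-9-oxo-12-[(triethylsilyl)oxy]prosta-5,7,10,14-tetraen-1-oate
Product: 24 methyl (5E,7Z,12R,14Z)-10-bromo-12-hydroxy-9-oxoprosta-5,7,10,14-tetraen-1-oate (the target)
Conditions: HF·pyridine, pyridine, THF, 0 °C
Reagents that add atoms: none
Why: Fluoride-driven cleavage of the tertiary triethylsilyl ether under buffered, non-basic conditions spares the cross-conjugated bromo dienone and the methyl ester, and the bis-allylic alcohol does not ionise because a cation at C12 would be a destabilised 4-oxocyclopentenyl cation.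

**Compound list**

1 | hept-1-yne | CCCCCC#C | starting material
2 | ethyl diazoacetate | CCOC(=O)C=[N+]=[N-] | starting material
3 | ethyl non-3-ynoate | CCCCCC#CCC(=O)OCC | intermediate
4 | allylmagnesium bromide | C=CC[Mg]Br | starting material
5 | dodec-1-en-6-yn-4-one | CCCCCC#CCC(=O)CC=C | intermediate (not isolated)
6 | 4-(oct-2-yn-1-yl)hepta-1,6-dien-4-ol | CCCCCC#CCC(O)(CC=C)CC=C | intermediate
7 | triethyl{[4-(oct-2-yn-1-yl)hepta-1,6-dien-4-yl]oxy}silane | CCCCCC#CCC(CC=C)(CC=C)O[Si](CC)(CC)CC | intermediate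
8 | 4-(oct-2-yn-1-yl)-4-[(triethylsilyl)oxy]heptane-1,2,6,7-tetrol (diastereomer mixture) | CCCCCC#CCC(CC(O)CO)(CC(O)CO)O[Si](CC)(CC)CC | intermediate (not isolated)
9 | 3-(oct-2-yn-1-yl)-3-[(triethylsilyl)oxy]pentanedial (achiral) | CCCCCC#CCC(CC=O)(CC=O)O[Si](CC)(CC)CC | intermediate
10 | (2R,4R)-2-hydroxy-4-(oct-2-yn-1-yl)-4-[(triethylsilyl)oxy]cyclopentan-1-one (OH trans to OSiEt3) | CCCCCC#CC[C@@]1(O[Si](CC)(CC)CC)C[C@@H](O)C(=O)C1 | intermediate
11 | (2R,4R)-2-hydroxy-4-[(2Z)-oct-2-en-1-yl]-4-[(triethylsilyl)oxy]cyclopentan-1-one | CCCCC/C=C\C[C@@]1(O[Si](CC)(CC)CC)C[C@@H](O)C(=O)C1 | intermediate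
12 | (2S,4S)-2-bromo-4-[(2Z)-oct-2-en-1-yl]-4-[(triethylsilyl)oxy]cyclopentan-1-one | CCCCC/C=C\C[C@@]1(O[Si](CC)(CC)CC)C[C@H](Br)C(=O)C1 | intermediate
13 | lithium (4S)-2-bromo-4-[(2Z)-oct-2-en-1-yl]-4-[(triethylsilyl)oxy]cyclopent-1-en-1-olate | CCCCC/C=C\C[C@@]1(O[Si](CC)(CC)CC)CC(Br)=C([O-])C1.[Li+] | intermediate (not isolated)
14 | (4S)-2-bromo-4-[(2Z)-oct-2-en-1-yl]-2-(phenylselanyl)-4-[(triethylsilyl)oxy]cyclopentan-1-one (C2 epimers) | CCCCC/C=C\C[C@@]1(O[Si](CC)(CC)CC)CC(Br)([Se]c2ccccc2)C(=O)C1 | intermediate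
15 | (4S)-2-bromo-4-[(2Z)-oct-2-en-1-yl]-2-(phenylseleninyl)-4-[(triethylsilyl)oxy]cyclopentan-1-one (selenoxide, isomer mixture at C2 and Se) | CCCCC/C=C\C[C@@]1(O[Si](CC)(CC)CC)CC(Br)([Se](=O)c2ccccc2)C(=O)C1 | intermediate (not isolated)
16 | (4S)-2-bromo-4-[(2Z)-oct-2-en-1-yl]-4-[(triethylsilyl)oxy]cyclopent-2-en-1-one | CCCCC/C=C\C[C@@]1(O[Si](CC)(CC)CC)C=C(Br)C(=O)C1 | intermediate
17 | lithium (3S)-5-bromo-3-[(2Z)-oct-2-en-1-yl]-3-[(triethylsilyl)oxy]cyclopenta-1,4-dien-1-olate | CCCCC/C=C\C[C@@]1(O[Si](CC)(CC)CC)C=C(Br)C([O-])=C1.[Li+] | intermediate (not isolated)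
18 | (4R,5Z)-2-bromo-5-(hydroxymethylidene)-4-[(2Z)-oct-2-en-1-yl]-4-[(triethylsilyl)oxy]cyclopent-2-en-1-one | CCCCC/C=C\C[C@@]1(O[Si](CC)(CC)CC)C=C(Br)C(=O)/C1=C\O | intermediate
19 | lithium (Z)-{(5R)-3-bromo-5-[(2Z)-oct-2-en-1-yl]-2-oxo-5-[(triethylsilyl)oxy]cyclopent-3-en-1-ylidene}methanolate (chelate) | CCCCC/C=C\C[C@@]1(O[Si](CC)(CC)CC)C=C(Br)C(=O)/C1=C\[O-].[Li+] | intermediate (not isolated)
20 | (Z)-{(5R)-3-bromo-5-[(2Z)-oct-2-en-1-yl]-2-oxo-5-[(triethylsilyl)oxy]cyclopent-3-en-1-ylidene}methyl trifluoromethanesulfonate | CCCCC/C=C\C[C@@]1(O[Si](CC)(CC)CC)C=C(Br)C(=O)/C1=C\OS(=O)(=O)C(F)(F)F | intermediate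
21 | methyl hex-5-ynoate | COC(=O)CCCC#C | starting material
22 | methyl (5E)-6-(4,4,5,5-tetramethyl-1,3,2-dioxaborolan-2-yl)hex-5-enoate | COC(=O)CCC/C=C/B1OC(C)(C)C(C)(C)O1 | intermediate
23 | methyl (5E,7Z,12R,14Z)-10-bromo-9-oxo-12-[(triethylsilyl)oxy]prosta-5,7,10,14-tetraen-1-oate | CCCCC/C=C\C[C@@]1(O[Si](CC)(CC)CC)C=C(Br)C(=O)/C1=C\C=C\CCCC(=O)OC | intermediate
24 | methyl (5E,7Z,12R,14Z)-10-bromo-12-hydroxy-9-oxoprosta-5,7,10,14-tetraen-1-oate | CCCCC/C=C\C[C@@]1(O)C=C(Br)C(=O)/C1=C\C=C\CCCC(=O)OC | target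

**Step count**

Total: 14 steps. Longest linear sequence: 13 steps (steps 1–11, 13 and 14, from hept-1-yne); step 12 prepares the side-chain boronate.

**Steps most likely to fail**

Step 5. What may go wrong: weak discrimination between the two enantiotopic formyl groups, or erosion of the selectivity through reversible ring opening and enediol shift under the basic conditions. The fallback uses known chemistry, sets out from 9 and returns at 10. Dialdehyde 9 is cyclised with an achiral thiazolium precatalyst (3-benzyl-5-(2-hydroxyethyl)-4-methylthiazolium chloride, Et3N, EtOH, rt), a known dialdehyde-to-ketol closure. After removal of the cis racemate this gives the racemic trans ketol, rac-(2R*,4R*)-2-hydroxy-4-(oct-2-yn-1-yl)-4-[(triethylsilyl)oxy]cyclopentan-1-one F1. F1 is resolved by preparative chromatography on an amylose tris(3,5-dimethylphenylcarbamate) stationary phase, which delivers 10 and sets aside its mirror image, (2S,4S)-2-hydroxy-4-(oct-2-yn-1-yl)-4-[(triethylsilyl)oxy]cyclopentan-1-one F2.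

Step 13. What may go wrong: competing insertion of zerovalent palladium into the C10–Br bond, leading to double coupling, or hydrolysis and Z/E scrambling of the enol triflate under the basic coupling conditions. The fallback sets out from 16 and returns at 23, bypassing steps 10 to 13; it makes the C7=C8 bond by aldol condensation instead of cross-coupling. The aldehyde methyl (5E)-7-oxohept-5-enoate F6 is prepared by Wittig reaction of methyl 5-oxopentanoate with (triphenylphosphoranylidene)acetaldehyde. The lithium dienolate 17 (LiN(SiMe3)2, THF, −78 °C) adds to it to give the aldol, methyl (5E)-7-{(5S)-3-bromo-5-[(2Z)-oct-2-en-1-yl]-2-oxo-5-[(triethylsilyl)oxy]cyclopent-3-en-1-yl}-7-hydroxyhept-5-enoate F7, as a diastereomer mixture. Mesylation (MsCl, Et3N, CH2Cl2, 0 °C) gives the corresponding methanesulfonate, methyl (5E)-7-{(5S)-3-bromo-5-[(2Z)-oct-2-en-1-yl]-2-oxo-5-[(triethylsilyl)oxy]cyclopent-3-en-1-yl}-7-(methanesulfonyloxy)hept-5-enoate F8. Elimination with DBU then gives 23 together with its 7E isomer, methyl (5E,7E,12R,14Z)-10-bromo-9-oxo-12-[(triethylsilyl)oxy]prosta-5,7,10,14-tetraen-1-oate F9, which is removed by chromatography.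

Step 8. What may go wrong: deprotonation at C8 instead of C10, followed by loss of silanolate or Favorskii-type collapse, so that selenium is not delivered to the bromine-bearing carbon. The fallback sets out from 12 and returns at 16; it brings in bromine by epoxide opening instead. Bromide is displaced by PhSeNa (from PhSeSePh and NaBH4, EtOH, 0 °C) to give the C10 selenide, (2R,4S)-4-[(2Z)-oct-2-en-1-yl]-2-(phenylselanyl)-4-[(triethylsilyl)oxy]cyclopentan-1-one F3. Oxidation with NaIO4 and selenoxide elimination give the plain enone, (4S)-4-[(2Z)-oct-2-en-1-yl]-4-[(triethylsilyl)oxy]cyclopent-2-en-1-one F4. Weitz–Scheffer epoxidation (H2O2, NaOH, MeOH, 0 °C), which does not touch the isolated Z alkene, gives the epoxy ketone, 4-[(2Z)-oct-2-en-1-yl]-4-[(triethylsilyl)oxy]-6-oxabicyclo[3.1.0]hexan-2-one F5 (C4 as in 16, epoxide face not defined). LiBr with a sulfonic acid ion-exchange resin in acetone then opens the epoxide at C10 with bromide and dehydrates the bromohydrin to 16.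

**Further compounds**

F1 | step 5 | rac-(2R*,4R*)-2-hydroxy-4-(oct-2-yn-1-yl)-4-[(triethylsilyl)oxy]cyclopentan-1-one (racemate, both enantiomers written) | CCCCCC#CC[C@@]1(O[Si](CC)(CC)CC)C[C@@H](O)C(=O)C1.CCCCCC#CC[C@]1(O[Si](CC)(CC)CC)C[C@H](O)C(=O)C1
F2 | step 5 | (2S,4S)-2-hydroxy-4-(oct-2-yn-1-yl)-4-[(triethylsilyl)oxy]cyclopentan-1-one | CCCCCC#CC[C@]1(O[Si](CC)(CC)CC)C[C@H](O)C(=O)C1
F3 | step 8 | (2R,4S)-4-[(2Z)-oct-2-en-1-yl]-2-(phenylselanyl)-4-[(triethylsilyl)oxy]cyclopentan-1-one | CCCCC/C=C\C[C@@]1(O[Si](CC)(CC)CC)C[C@@H]([Se]c2ccccc2)C(=O)C1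
F4 | step 8 | (4S)-4-[(2Z)-oct-2-en-1-yl]-4-[(triethylsilyl)oxy]cyclopent-2-en-1-one | CCCCC/C=C\C[C@@]1(O[Si](CC)(CC)CC)C=CC(=O)C1
F5 | step 8 | 4-[(2Z)-oct-2-en-1-yl]-4-[(triethylsilyl)oxy]-6-oxabicyclo[3.1.0]hexan-2-one (C4 as in 16, epoxide face not defined) | CCCCC/C=C\C[C@@]1(O[Si](CC)(CC)CC)C2OC2C(=O)C1
F6 | step 13 | methyl (5E)-7-oxohept-5-enoate | COC(=O)CCC/C=C/C=O
F7 | step 13 | methyl (5E)-7-{(5S)-3-bromo-5-[(2Z)-oct-2-en-1-yl]-2-oxo-5-[(triethylsilyl)oxy]cyclopent-3-en-1-yl}-7-hydroxyhept-5-enoate (diastereomer mixture) | CCCCC/C=C\C[C@@]1(O[Si](CC)(CC)CC)C=C(Br)C(=O)C1C(O)/C=C/CCCC(=O)OC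
F8 | step 13 | methyl (5E)-7-{(5S)-3-bromo-5-[(2Z)-oct-2-en-1-yl]-2-oxo-5-[(triethylsilyl)oxy]cyclopent-3-en-1-yl}-7-(methanesulfonyloxy)hept-5-enoate (diastereomer mixture) | CCCCC/C=C\C[C@@]1(O[Si](CC)(CC)CC)C=C(Br)C(=O)C1C(OS(C)(=O)=O)/C=C/CCCC(=O)OC
F9 | step 13 | methyl (5E,7E,12R,14Z)-10-bromo-9-oxo-12-[(triethylsilyl)oxy]prosta-5,7,10,14-tetraen-1-oate | CCCCC/C=C\C[C@@]1(O[Si](CC)(CC)CC)C=C(Br)C(=O)/C1=C/C=C/CCCC(=O)OC
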